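**Retrosynthetic overview**
- The target comes from acetylation of the C14 alcohol. Before that, one CrCl2-mediated intramolecular allylation closes the 14-membered ring at C1–C14: the β-carbon of a 3-(bromomethyl)butenolide (a lactone homoenolate, normally an acceptor carbon) attacks a tethered aldehyde carbon, which also unveils the exocyclic methylene and sets C1 and C14.
- Ring order: epoxide (hydroxyl-directed, threo-selective), then butenolide (ring-closing metathesis of a 2-(bromomethyl)acrylate of a vinyl carbinol), then macrocycle.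
- C2 is set by a catalytic asymmetric vinyl addition to an (E)-enal; it then controls C3/C4 and, through the butenolide, C1/C14.
- The C2–C13 chain with both E-alkenes is (2E,6E)-farnesol; C14 is added at the terminal (E)-methyl by SeO2 oxidation, methylenation and hydroboration.

Assumption: cembrane numbering is used for the macrocycle (C1 ring-fusion CH, C2 lactone O–CH, C3/C4 epoxide, C14 acetoxy carbon, C16 lactone C=O, C15=C17 exocyclic methylene), so the target is (1R,2S,3R,4R,14S,7E,11E); (2E,6E)-farnesol and 2-(bromomethyl)acrylic acid are taken as commercial.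

**Route**

Step 1
Reactants: 1 (2E,6E)-farnesol
Product: 2 (2E,6E)-farnesyl acetate
Conditions: Ac2O, pyridine, DMAP (cat.), CH2Cl2, 0 °C → rt
Reagents that add atoms: acetic anhydride, CC(=O)OC(C)=O
Why: Standard DMAP-catalysed O-acetylation masks the allylic alcohol so that the following SeO2 oxidation touches only the distal prenyl terminus; no stereocentre is formed.

Step 2
Reactants: 2 (2E,6E)-farnesyl acetate
Product: 4 (2E,6E,10E)-3,7,11-trimethyl-12-oxododeca-2,6,10-trien-1-yl acetate, via 12-hydroxyfarnesyl acetate 3 (not isolated)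
Conditions: SeO2 (0.2 equiv), t-BuOOH (3 equiv), salicylic acid (0.1 equiv), CH2Cl2, rt; filter, then MnO2 (10 equiv), CH2Cl2, rt
Reagents that add atoms: tert-butyl hydroperoxide, CC(C)(C)OO
Why: Catalytic SeO2 allylic oxidation (ene reaction, then [2,3]-sigmatropic shift) is selective for the (E)-methyl of the terminal trisubstituted alkene of farnesyl esters, and MnO2 converges the crude alcohol/aldehyde mixture to the (E)-enal because it oxidises only allylic alcohols; the geometry of the future C11=C12 alkene is fixed here.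

Step 3
Reactants: 4 (2E,6E,10E)-3,7,11-trimethyl-12-oxododeca-2,6,10-trien-1-yl acetate
Product: 5 (2E,6E,10E)-3,7,11-trimethyltrideca-2,6,10,12-tetraen-1-yl acetate
Conditions: Ph3PCH3Br, KN(SiMe3)2, THF, −78 → 0 °C
Reagents that add atoms: methyltriphenylphosphonium bromide, C[P+](c1ccccc1)(c1ccccc1)c1ccccc1.[Br-]
Why: Wittig methylenation of the enal by the non-stabilised ylide is much faster at low temperature than attack on the acetate and installs the future C14 as the terminal CH2 of a 1,3-diene.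

Step 4
Reactants: 5 (2E,6E,10E)-3,7,11-trimethyltrideca-2,6,10,12-tetraen-1-yl acetate
Product: 8 (2E,6E,10E)-3,7,11-trimethyltrideca-2,6,10-triene-1,13-diol, via B-alkyl-9-BBN adduct 6 (not isolated), via 13-hydroxy acetate 7 (not isolated)
Conditions: 9-BBN (1.3 equiv), THF, 0 °C → rt; then 3 M NaOH, 30% H2O2, 0 °C → rt, 3 h
Reagents that add atoms: hydrogen peroxide, OO; 9-borabicyclo[3.3.1]nonane, [H]B1C2CCCC1CCC2 (its boron stays only in intermediate 6)
Why: Brown hydroboration with bulky 9-BBN is anti-Markovnikov and occurs only at the monosubstituted vinyl terminus of the diene (trisubstituted alkenes are inert), and the alkaline peroxide oxidation of the C–B bond also saponifies the acetate, giving the diol in one operation.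

Step 5
Reactants: 8 (2E,6E,10E)-3,7,11-trimethyltrideca-2,6,10-triene-1,13-diol
Product: 9 (2E,6E,10E)-13-hydroxy-3,7,11-trimethyltrideca-2,6,10-trienal
Conditions: MnO2 (20 equiv), CH2Cl2, rt
Reagents that add atoms: none
Why: MnO2 oxidises allylic but not saturated primary alcohols, so only the C1 alcohol becomes the (E)-enal (chemoselective allylic oxidation).

Step 6
Reactants: 9 (2E,6E,10E)-13-hydroxy-3,7,11-trimethyltrideca-2,6,10-trienal
Product: 10 (2E,6E,10E)-3,7,11-trimethyl-13-(triethylsilyloxy)trideca-2,6,10-trienal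
Conditions: TESCl, imidazole, CH2Cl2, 0 °C
Reagents that add atoms: chlorotriethylsilane, CC[Si](Cl)(CC)CC
Why: Routine silylation of the remaining primary alcohol gives an ether that survives the organozinc, peroxide, carbodiimide and ruthenium steps that follow.

Step 7
Reactants: 10 (2E,6E,10E)-3,7,11-trimethyl-13-(triethylsilyloxy)trideca-2,6,10-trienal
Product: 11 (3S,4E,8E,12E)-5,9,13-trimethyl-15-(triethylsilyloxy)pentadeca-1,4,8,12-tetraen-3-ol
Conditions: Zn(CH=CH2)2 (2 equiv), (−)-MIB [(2S)-3-exo-morpholinoisoborneol] (10 mol%), toluene/hexane, −20 → 0 °C; aq. NH4Cl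
Reagents that add atoms: divinylzinc, C=C[Zn]C=C
Why: Amino-alcohol-catalysed enantioselective 1,2-addition of a diorganozinc (Noyori–Oppolzer type) delivers vinyl to the Si face of the enal with (−)-MIB, the facial sense that gives (S)-carbinols from aryl and unsaturated aldehydes, so the future C2 is set as S.

Step 8
Reactants: 11 (3S,4E,8E,12E)-5,9,13-trimethyl-15-(triethylsilyloxy)pentadeca-1,4,8,12-tetraen-3-ol
Product: 12 (1S)-1-{(2R,3R)-3-[(3E,7E)-4,8-dimethyl-10-(triethylsilyloxy)deca-3,7-dien-1-yl]-3-methyloxiran-2-yl}prop-2-en-1-ol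
Conditions: VO(acac)2 (5 mol%), t-BuOOH (1.3 equiv, in decane), toluene, 0 °C
Reagents that add atoms: tert-butyl hydroperoxide, CC(C)(C)OO
Why: Hydroxyl-directed vanadium-catalysed epoxidation (Sharpless–Michaelson type) reacts only at the electron-rich trisubstituted allylic alkene, and because that alkene has a methyl cis to the carbinol, A(1,3) strain puts the carbinol H in the alkene plane so that oxygen is delivered syn to OH, giving the threo (2R,3R) epoxide next to the (S)-carbinol (about 6:1 expected from close models; the erythro isomer is removed by chromatography).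

Step 9
Reactants: 12 (1S)-1-{(2R,3R)-3-[(3E,7E)-4,8-dimethyl-10-(triethylsilyloxy)deca-3,7-dien-1-yl]-3-methyloxiran-2-yl}prop-2-en-1-ol; 13 2-(bromomethyl)acrylic acid
Product: 14 (1S)-1-{(2R,3R)-3-[(3E,7E)-4,8-dimethyl-10-(triethylsilyloxy)deca-3,7-dien-1-yl]-3-methyloxiran-2-yl}prop-2-en-1-yl 2-(bromomethyl)acrylate
Conditions: DCC (1.5 equiv), DMAP (5 mol%), CH2Cl2, −20 → 0 °C
Reagents that add atoms: none
Why: Steglich esterification acylates the hindered secondary alcohol under near-neutral conditions with retention at C2 and without Payne rearrangement, while low temperature and only catalytic DMAP limit SN2′ attack of the amine on the bromomethyl acrylate.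

Step 10
Reactants: 14 (1S)-1-{(2R,3R)-3-[(3E,7E)-4,8-dimethyl-10-(triethylsilyloxy)deca-3,7-dien-1-yl]-3-methyloxiran-2-yl}prop-2-en-1-yl 2-(bromomethyl)acrylate
Product: 15 (5S)-3-(bromomethyl)-5-{(2R,3R)-3-[(3E,7E)-4,8-dimethyl-10-(triethylsilyloxy)deca-3,7-dien-1-yl]-3-methyloxiran-2-yl}furan-2(5H)-one
Conditions: second-generation Hoveyda–Grubbs catalyst RuCl2(H2IMes)(=CH-C6H4-2-OiPr) (7 mol%), toluene (5 mM), 80 °C, Ar sparge
Reagents that add atoms: none
Why: Ring-closing metathesis starts at the monosubstituted vinyl group and closes onto the 1,1-disubstituted acrylate to give the five-membered butenolide with loss of ethylene, the trisubstituted chain alkenes and the allylic bromide being inert to the phosphine-free ruthenium carbene; C2 is untouched.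

Step 11
Reactants: 15 (5S)-3-(bromomethyl)-5-{(2R,3R)-3-[(3E,7E)-4,8-dimethyl-10-(triethylsilyloxy)deca-3,7-dien-1-yl]-3-methyloxiran-2-yl}furan-2(5H)-one
Product: 17 (3E,7E)-10-{(2R,3R)-3-[(2S)-4-(bromomethyl)-5-oxo-2,5-dihydrofuran-2-yl]-2-methyloxiran-2-yl}-3,7-dimethyldeca-3,7-dienal, via primary alcohol 16 (not isolated)
Conditions: IBX (3 equiv), DMSO, rt; crude aldehyde used at once
Reagents that add atoms: none
Why: IBX in DMSO cleaves primary triethylsilyl ethers and oxidises the freed alcohol in the same flask (one-pot desilylation/IBX oxidation) under base-free, near-neutral conditions, which avoids epoxide opening, butenolide epimerisation and conjugation of the β,γ-unsaturated aldehyde.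

Step 12
Reactants: 17 (3E,7E)-10-{(2R,3R)-3-[(2S)-4-(bromomethyl)-5-oxo-2,5-dihydrofuran-2-yl]-2-methyloxiran-2-yl}-3,7-dimethyldeca-3,7-dienal
Product: 19 (1R,2S,3R,4R,14S,7E,11E)-3,4-epoxy-14-hydroxycembra-7,11,15(17)-trien-16,2-olide, via allylchromium dichloride 18 (not isolated)
Conditions: CrCl2 (8 equiv), 4 Å MS, THF, rt, 17 added over 12 h (final 2 mM); aq. NH4Cl work-up
Reagents that add atoms: none
Why: In this intramolecular Nozaki–Hiyama (Barbier-type) allylation two equivalents of divalent chromium turn the allylic bromide into an allylchromium species whose lactone β-carbon C1 is nucleophilic (homoenolate, d3 reactivity) and attacks the tethered aldehyde through a six-membered chair with allylic transposition, which creates the exocyclic methylene; attack on the butenolide face anti to the C2 epoxy side chain gives the trans fusion (1R), and the ring-locked E-type allyl unit with a pseudo-equatorial aldehyde substituent gives the anti carbinol (14S), the same sense as in intermolecular Barbier additions of 3-(bromomethyl)furan-2(5H)-one and in CrCl2 macrocyclisations of allylic bromides onto aldehydes.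

Step 13
Reactants: 19 (1R,2S,3R,4R,14S,7E,11E)-3,4-epoxy-14-hydroxycembra-7,11,15(17)-trien-16,2-olide
Product: 20 (1R,2S,3R,4R,14S,7E,11E)-14-acetoxy-3,4-epoxycembra-7,11,15(17)-trien-16,2-olide (CNP0294029.1)
Conditions: Ac2O, pyridine, DMAP (cat.), CH2Cl2, 0 °C
Reagents that add atoms: acetic anhydride, CC(=O)OC(C)=O
Why: Standard acetylation of the secondary alcohol, run promptly so that the C14 hydroxyl cannot translactonise onto the lactone carbonyl; no stereocentre changes.

**Compound list**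
1 | (2E,6E)-farnesol | CC(C)=CCC/C(C)=C/CC/C(C)=C/CO | starting material
2 | (2E,6E)-farnesyl acetate | CC(C)=CCC/C(C)=C/CC/C(C)=C/COC(C)=O | intermediate
3 | (2E,6E,10E)-12-hydroxy-3,7,11-trimethyldodeca-2,6,10-trien-1-yl acetate (not isolated) | OC/C(C)=C/CC/C(C)=C/CC/C(C)=C/COC(C)=O | intermediate
4 | (2E,6E,10E)-3,7,11-trimethyl-12-oxododeca-2,6,10-trien-1-yl acetate | O=C/C(C)=C/CC/C(C)=C/CC/C(C)=C/COC(C)=O | intermediate
5 | (2E,6E,10E)-3,7,11-trimethyltrideca-2,6,10,12-tetraen-1-yl acetate | C=C/C(C)=C/CC/C(C)=C/CC/C(C)=C/COC(C)=O | intermediate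
6 | (2E,6E,10E)-13-(9-borabicyclo[3.3.1]nonan-9-yl)-3,7,11-trimethyltrideca-2,6,10-trien-1-yl acetate (not isolated) | CC(=O)OC/C=C(C)/CC/C=C(C)/CC/C=C(C)/CCB1C2CCCC1CCC2 | intermediate
7 | (2E,6E,10E)-13-hydroxy-3,7,11-trimethyltrideca-2,6,10-trien-1-yl acetate (not isolated) | OCC/C(C)=C/CC/C(C)=C/CC/C(C)=C/COC(C)=O | intermediate
8 | (2E,6E,10E)-3,7,11-trimethyltrideca-2,6,10-triene-1,13-diol | OCC/C(C)=C/CC/C(C)=C/CC/C(C)=C/CO | intermediate
9 | (2E,6E,10E)-13-hydroxy-3,7,11-trimethyltrideca-2,6,10-trienal | OCC/C(C)=C/CC/C(C)=C/CC/C(C)=C/C=O | intermediate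
10 | (2E,6E,10E)-3,7,11-trimethyl-13-(triethylsilyloxy)trideca-2,6,10-trienal | CC[Si](CC)(CC)OCC/C(C)=C/CC/C(C)=C/CC/C(C)=C/C=O | intermediate
11 | (3S,4E,8E,12E)-5,9,13-trimethyl-15-(triethylsilyloxy)pentadeca-1,4,8,12-tetraen-3-ol | C=C[C@H](O)/C=C(C)/CC/C=C(C)/CC/C=C(C)/CCO[Si](CC)(CC)CC | intermediate
12 | (1S)-1-{(2R,3R)-3-[(3E,7E)-4,8-dimethyl-10-(triethylsilyloxy)deca-3,7-dien-1-yl]-3-methyloxiran-2-yl}prop-2-en-1-ol | C=C[C@H](O)[C@H]1O[C@]1(C)CC/C=C(C)/CC/C=C(C)/CCO[Si](CC)(CC)CC | intermediate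
13 | 2-(bromomethyl)acrylic acid | C=C(CBr)C(=O)O | starting material
14 | (1S)-1-{(2R,3R)-3-[(3E,7E)-4,8-dimethyl-10-(triethylsilyloxy)deca-3,7-dien-1-yl]-3-methyloxiran-2-yl}prop-2-en-1-yl 2-(bromomethyl)acrylate | C=C[C@H](OC(=O)C(=C)CBr)[C@H]1O[C@]1(C)CC/C=C(C)/CC/C=C(C)/CCO[Si](CC)(CC)CC | intermediate
15 | (5S)-3-(bromomethyl)-5-{(2R,3R)-3-[(3E,7E)-4,8-dimethyl-10-(triethylsilyloxy)deca-3,7-dien-1-yl]-3-methyloxiran-2-yl}furan-2(5H)-one | O=C1O[C@@H](C=C1CBr)[C@H]1O[C@]1(C)CC/C=C(C)/CC/C=C(C)/CCO[Si](CC)(CC)CC | intermediate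
16 | (5S)-3-(bromomethyl)-5-{(2R,3R)-3-[(3E,7E)-10-hydroxy-4,8-dimethyldeca-3,7-dien-1-yl]-3-methyloxiran-2-yl}furan-2(5H)-one (not isolated) | O=C1O[C@@H](C=C1CBr)[C@H]1O[C@]1(C)CC/C=C(C)/CC/C=C(C)/CCO | intermediate
17 | (3E,7E)-10-{(2R,3R)-3-[(2S)-4-(bromomethyl)-5-oxo-2,5-dihydrofuran-2-yl]-2-methyloxiran-2-yl}-3,7-dimethyldeca-3,7-dienal | O=C1O[C@@H](C=C1CBr)[C@H]1O[C@]1(C)CC/C=C(C)/CC/C=C(C)/CC=O | intermediate
18 | allylchromium dichloride of 17 (trivalent chromium on the former CH2Br carbon; not isolated) | O=C1O[C@@H](C=C1C[Cr](Cl)Cl)[C@H]1O[C@]1(C)CC/C=C(C)/CC/C=C(C)/CC=O | intermediate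
19 | (1R,2S,3R,4R,14S,7E,11E)-3,4-epoxy-14-hydroxycembra-7,11,15(17)-trien-16,2-olide: 14-membered carbocycle trans-fused at C1/C2 to an α-methylene-γ-butyrolactone, C3–C4 epoxide, free OH at C14 | C=C1C(=O)O[C@H]2[C@H]1[C@@H](O)C/C(C)=C/CC/C(C)=C/CC[C@@]1(C)O[C@H]21 | intermediate
20 | (1R,2S,3R,4R,14S,7E,11E)-14-acetoxy-3,4-epoxycembra-7,11,15(17)-trien-16,2-olide (CNP0294029.1) | C=C1C(=O)O[C@H]2[C@H]1[C@@H](OC(C)=O)C/C(C)=C/CC/C(C)=C/CC[C@@]1(C)O[C@H]21 | target

**Step count and risks**

Total steps: 13. Longest linear sequence: 13 steps (fully linear from 1).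

Steps most likely to fail:

Step 12 (macrocyclisation). Risks are oligomerisation, protonation of the allylchromium, imperfect face selectivity in the ring-forming transition state and translactonisation of the C14 alkoxide. Fallback, setting out from 15: borylation catalysed by zerovalent palladium (Pd2(dba)3, bis(pinacolato)diboron, THF) replaces bromide by boron to give the allyl pinacolboronate F1. Desilylation/oxidation as in step 11 gives the boronate aldehyde F2. This is cyclised without any reducing metal by intramolecular allylboration (dilute toluene, catalytic diphenyl phosphate) through the same closed chair to the O-boryl macrocycle F3. Its B–O bond is hydrolysed on work-up, and the route is rejoined at 19.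

Step 10 (ring-closing metathesis with the allylic bromide already in place; step 9 shares the risk through amine attack on the bromomethyl acrylate). Fallback, setting out from 13 and 12: the bromide is introduced only after ring closure. Sodium 4-methoxybenzyl oxide (from the alcohol and NaH) displaces the bromide of 13 to give 2-{[(4-methoxybenzyl)oxy]methyl}acrylic acid F4. Steglich coupling with 12 gives the ester F5, and ring-closing metathesis gives the 3-[(4-methoxybenzyloxy)methyl]butenolide F6. Buffered DDQ frees the 3-(hydroxymethyl)butenolide F7, and Appel bromination (CBr4, PPh3) rejoins the route at 15.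

Step 7 (asymmetric vinylation; salt-free divinylzinc and the ee on a β,β-disubstituted enal are the weak points). Fallback, setting out from 10: CH2=CHMgBr in THF gives the racemic carbinol F8. This is resolved by lipase-catalysed acylation (Amano PS lipase, vinyl acetate, hexane), in which the (R)-enantiomer is converted into the (R)-acetate F9. The unreacted (S)-alcohol is 11, where the route is rejoined.

Further compounds
F1 | step 12 | (5S)-5-{(2R,3R)-3-[(3E,7E)-4,8-dimethyl-10-(triethylsilyloxy)deca-3,7-dien-1-yl]-3-methyloxiran-2-yl}-3-[(4,4,5,5-tetramethyl-1,3,2-dioxaborolan-2-yl)methyl]furan-2(5H)-one | O=C1O[C@@H](C=C1CB2OC(C)(C)C(C)(C)O2)[C@H]3O[C@]3(C)CC/C=C(C)/CC/C=C(C)/CCO[Si](CC)(CC)CC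
F2 | step 12 | (3E,7E)-3,7-dimethyl-10-{(2R,3R)-2-methyl-3-[(2S)-5-oxo-4-[(4,4,5,5-tetramethyl-1,3,2-dioxaborolan-2-yl)methyl]-2,5-dihydrofuran-2-yl]oxiran-2-yl}deca-3,7-dienal | O=C1O[C@@H](C=C1CB2OC(C)(C)C(C)(C)O2)[C@H]3O[C@]3(C)CC/C=C(C)/CC/C=C(C)/CC=O
F3 | step 12 | 14-O-(4,4,5,5-tetramethyl-1,3,2-dioxaborolan-2-yl) derivative of 19 | C=C1C(=O)O[C@H]2[C@H]1[C@@H](OB3OC(C)(C)C(C)(C)O3)C/C(C)=C/CC/C(C)=C/CC[C@@]1(C)O[C@H]21
F4 | step 10 | 2-{[(4-methoxybenzyl)oxy]methyl}acrylic acid | C=C(COCc1ccc(OC)cc1)C(=O)O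
F5 | step 10 | (1S)-1-{(2R,3R)-3-[(3E,7E)-4,8-dimethyl-10-(triethylsilyloxy)deca-3,7-dien-1-yl]-3-methyloxiran-2-yl}prop-2-en-1-yl 2-{[(4-methoxybenzyl)oxy]methyl}acrylate | C=C[C@H](OC(=O)C(=C)COCc1ccc(OC)cc1)[C@H]2O[C@]2(C)CC/C=C(C)/CC/C=C(C)/CCO[Si](CC)(CC)CC
F6 | step 10 | (5S)-5-{(2R,3R)-3-[(3E,7E)-4,8-dimethyl-10-(triethylsilyloxy)deca-3,7-dien-1-yl]-3-methyloxiran-2-yl}-3-{[(4-methoxybenzyl)oxy]methyl}furan-2(5H)-one | O=C1O[C@@H](C=C1COCc2ccc(OC)cc2)[C@H]3O[C@]3(C)CC/C=C(C)/CC/C=C(C)/CCO[Si](CC)(CC)CC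
F7 | step 10 | (5S)-5-{(2R,3R)-3-[(3E,7E)-4,8-dimethyl-10-(triethylsilyloxy)deca-3,7-dien-1-yl]-3-methyloxiran-2-yl}-3-(hydroxymethyl)furan-2(5H)-one | O=C1O[C@@H](C=C1CO)[C@H]3O[C@]3(C)CC/C=C(C)/CC/C=C(C)/CCO[Si](CC)(CC)CC
F8 | step 7 | racemic (4E,8E,12E)-5,9,13-trimethyl-15-(triethylsilyloxy)pentadeca-1,4,8,12-tetraen-3-ol | C=CC(O)/C=C(C)/CC/C=C(C)/CC/C=C(C)/CCO[Si](CC)(CC)CC
F9 | step 7 | (3R,4E,8E,12E)-5,9,13-trimethyl-15-(triethylsilyloxy)pentadeca-1,4,8,12-tetraen-3-yl acetate | C=C[C@@H](OC(C)=O)/C=C(C)/CC/C=C(C)/CC/C=C(C)/CCO[Si](CC)(CC)CC
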